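If you act on a flask, first compare two times: the time it needs to settle and the wait you allow it.

| flask | substrate | reagent | free catalyst | impurity | temperature | remark | time |
|---|---|---|---|---|---|---|---|
| east | 10 mM | 30 mM | 0.93 mM | 0.14 mM | 80 °C | the very flask that is asked about, followed so far |  |
| north-west | 10 mM | 30 mM | 0.93 mM | 0.14 mM | 65 °C | run made earlier |  |
| flask | 10 mM | 30.0 mM | 0.93 mM | 0.14 mM | 80 °C |  | 15 min |

| run | time / min | target / % |
|---|---|---|
| east | 1.00 | 14.9 |
| east | 3.00 | 11.9 |
| east | 6.00 | 9.4 |
| east | 8.00 | 10.8 |
| east | 12.0 | 9.2 |
| north-west | 2.00 | 24.8 |
| north-west | 6.00 | 13.8 |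
| north-west | 12.0 | 10.2 |
| north-west | 15.0 | 9.9 |
| north-west | 25.0 | 8.8 |

(readings scatter by 1 percentage point)

- target, in percent of the substrate first charged, at 15 min
- the remedy with the largest gain of target, or "none" below 2 percentage points (Tuesday's / Saturday's / Sunday's / Wednesday's / Thursday's / none)
- target present, with what was taken out counted in, in percent of the substrate first charged, after Saturday's
- target present, with what was taken out counted in, in percent of the substrate first charged, after Sunday's

- Tuesday's: change nothing and wait 5.0 min more
- Saturday's: at 15 min add free catalyst, 100% of the amount charged, then wait 5.0 min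
- Sunday's: at 15 min raise the temperature by 25 K, then wait 5.0 min
- Wednesday's: at 15 min add reagent, 50.0% of the amount charged, then wait 5.0 min
- Thursday's: at 15 min take out 90% of the target then present, then wait 5.0 min

- what is taken out of target is counted as made
- the analysis behind the earlier runs scatters by 1 percentage point, standard deviation
- additions bring no volume worth counting

Read the east run, which is the asked flask followed so far. Its last readings, 9.4%, 10.8% and 9.2%, scatter about their mean, so take 9.80% of the charge as the plateau. The excess of target over that plateau goes from 5.1 percentage points at 1.00 min to 2.1 points at 3.00 min, so it drops by a factor of two every 1.56 min; call this the settling time, a reading with the scatter in it.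

Hold it against the wait of 5.0 min: the ratio is 3.21, so by this reading a disturbance of the target keeps 10.9% of itself at the end of the wait. The asked time of 15 min is longer than that wait, so reckon the target then as the plateau. Thursday's takes out 90% of that plateau; if the flask refills towards the same plateau at the same pace, the counted target gains 7.9 points. As an estimate, put Saturday's and Sunday's near the plateau: they take no target out, and the north-west run, though at the lower temperature of 65 °C, has its last reading 1 point below that plateau.

The forecast gives 9.4% (8.6% to 10.2%), 9% after Saturday's, 9% after Sunday's and Thursday's as best, saying “A plateau that ignores temperature points to a balance”.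

The flask gives 9.97%, 9.96% after Saturday's and 9.07% after Sunday's; Thursday's is best with 7.8 points, and Wednesday's gains 2.4 points.

    substrate + reagent ⇌ target (K = 120 /M, k = 3.50 /M/s, Ea = 69.0 kJ/mol, ΔH = −60.0 kJ/mol)
    substrate + reagent ⇌ isomer of the product A (K = 97.0 /M, k = 1.20 /M/s, Ea = 63.0 kJ/mol, ΔH = −85.0 kJ/mol)
    target + free catalyst ⇌ isomer of the product A + free catalyst, rate k3*[free catalyst]*[target] forward; the back reaction follows from the equilibrium constant (k = 35.0 /M/s, Ea = 51.0 kJ/mol)
    target ⇌ isomer of the product B (K = 1.90, k = 0.0220 /s, Ea = 100 kJ/mol, ΔH = −55.0 kJ/mol)
    substrate ⇌ dormant form (K = 19.0, k = 0.0700 /s, Ea = 101 kJ/mol, ΔH = −45.0 kJ/mol)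
    free catalyst + impurity → spent catalyst (k = 2000 /M/s, Ea = 51.0 kJ/mol)
    (constants at 80 °C)

Carry the settling time to the north-west run, where its own readings give 3.27 min with the last reading as plateau. From 12.0 min the rule leaves 0.74 points of excess at 15.0 min, and the simulated north-west run still falls 0.9 points from then to 25.0 min. In the asked flask the rule leaves 0.01 points at 15 min. Left until 150 min, that flask holds 9.96% of target, while isomer of the product A goes from 8.06% to 8.05%.

Readings and results come from a simulation with constants of no real substance; noise was put on by code.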